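**Assumptions (one line each)**
- Iridoid numbering is used: C1 acylal, O2, C3=C4 enol ether, C11 on C4, C5–C9 ring fusion, C6 CH2, C7 carbinol, C8 quaternary, C10 on C8.
- Genipin is commercial as the single natural enantiomer. The lactol configuration at C1 is irrelevant until step 5, where C1 is set.
- Acylation of the equilibrating lactol is assumed to give mainly the anomeric-effect (natural 1S) acylal, with the minor epimer removed by chromatography.
- The target's C1, C5 and C9 match natural genipin (1R/4aS/7aS), and C7-OH and C10 are β (on the H5/H9 face). C8-OH is α.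

**Retrosynthesis**
1. The target comes from anti opening of a 7β,8β-epoxide by the neighbouring 10-OAc (anchimeric acetoxonium, then water). This inverts C8 to give 8α-OH, keeps 7β-OH, and puts CH2OAc β.
2. That epoxide comes from convex-face epoxidation of the C7=C8 alkene of genipin. This must be done while the C4 ester still deactivates the enol ether.
3. The C11 CH2OiVal comes from DIBAL reduction of the C4 ester, with C1 and C10 silylated. The C1 isovalerate acylal is made after the anomeric silyl ether is removed.
4. No ring of the cis-fused cyclopenta[c]pyran is built, because the chiral pool supplies it. The oxirane is formed in step 2 and opened in step 8, and the dioxolanylium in step 8 is transient.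

**Route**

Step 1
Reactants: 1 genipin; 2 tert-butyldimethylsilyl chloride
Product: 3 1,10-bis-O-TBS genipin
Conditions: TBSCl (2.5 equiv), imidazole, DMF, rt
Reagents that add atoms: TBSCl, CC(C)(C)[Si](C)(C)Cl
Why: Silylation of the lactol and primary allylic OH protects them for the hydride and epoxidation steps. The lactol silyl ether may form as an anomeric mixture, which is harmless because C1 is re-set in step 5.

Step 2
Reactants: 3; 4 mCPBA
Product: 5 7β,8β-epoxide of 3
Conditions: mCPBA, NaHCO3, CH2Cl2, 0 °C to rt
Reagents that add atoms: mCPBA, OOC(=O)c1cccc(Cl)c1 (adds one O)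
Why: Prilezhaev epoxidation takes the electron-richer C7=C8 alkene, because the C3=C4 enol ether is deactivated by the conjugated ester. The peracid approaches the convex β-face (H5/H9 side), which sets C7 and C8 as 7β,8β-epoxide.

Step 3
Reactants: 5
Product: 6 C11 allylic alcohol (CO2Me reduced to CH2OH)
Conditions: DIBAL-H (4 equiv), CH2Cl2, −78 °C to −40 °C; Rochelle-salt workup
Reagents that add atoms: none
Why: DIBAL reduces the vinylogous carbonate ester to the allylic alcohol, and the silyl ethers and the trisubstituted epoxide are untouched at low temperature. The acid-free workup protects the now electron-rich enol ether. No stereocentre is created.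

Step 4
Reactants: 6
Product: 7 lactol (C1-OH free, C10-OTBS retained)
Conditions: TBAF (1.1 equiv), AcOH (1.1 equiv), THF, 0 °C
Reagents that add atoms: none
Why: The anomeric silyl ether (more acidic O–H, better leaving group) is cleaved faster by buffered fluoride than the primary TBS ether. The lactol is used crude, immediately in step 5.

Step 5
Reactants: 7; 8 isovaleryl chloride
Product: 9 1,11-di-O-isovaleryl-10-O-TBS-7β,8β-epoxide
Conditions: iValCl (2.6 equiv), pyridine, DMAP (cat.), CH2Cl2, 0 °C
Reagents that add atoms: isovaleryl chloride, CC(C)CC(=O)Cl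
Why: Acylation of the C11 primary OH and the lactol installs both isovalerates in one step. The C1 acylal stereocentre is set by acylation of the equilibrating lactol, favouring the anomeric-effect (natural 1S) isomer.

Step 6
Reactants: 9
Product: 10 10-OH epoxy alcohol
Conditions: TBAF (2 equiv), AcOH (2 equiv), THF, 0 °C to rt
Reagents that add atoms: none
Why: Buffering with AcOH removes the primary TBS while sparing the acylal and esters, and suppresses Payne rearrangement of the 2,3-epoxy alcohol. No stereocentre changes.

Step 7
Reactants: 10; 11 acetic anhydride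
Product: 12 10-OAc epoxide
Conditions: Ac2O (1.5 equiv), pyridine, DMAP (cat.), CH2Cl2, 0 °C
Reagents that add atoms: acetic anhydride, CC(=O)OC(C)=O
Why: Simple O-acetylation of the only free OH. The acetate is the internal nucleophile for step 8.

Step 8
Reactants: 12; 13 water
Product: 14 target
Conditions: Sc(OTf)3 (10 mol %), MeCN/H2O 20:1, 0 °C; then Et3N/NaHCO3 work-up
Reagents that add atoms: water, O
Why: The Lewis-acid-activated tertiary C8–O bond is attacked anti, from the α-face, by the 10-OAc carbonyl. This gives a spiro 1,3-dioxolan-2-ylium with inversion at C8, a neighbouring-group epoxide opening, while the C7–O bond is retained as 7β-OH. Water hydrolyses the orthoester, and any 8-OAc isomer migrates to the primary 10-OH under mild base, giving 8α-OH/10β-CH2OAc.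

**Compound list**

1 | genipin, methyl (1R,4aS,7aS)-1-hydroxy-7-(hydroxymethyl)-1,4a,5,7a-tetrahydrocyclopenta[c]pyran-4-carboxylate | COC(=O)C1=CO[C@@H](O)[C@@H]2C(CO)=CC[C@H]12 | starting material
2 | tert-butyldimethylsilyl chloride | CC(C)(C)[Si](C)(C)Cl | starting material (reagent)
3 | 1,10-bis-O-TBS genipin | COC(=O)C1=CO[C@@H](O[Si](C)(C)C(C)(C)C)[C@@H]2C(CO[Si](C)(C)C(C)(C)C)=CC[C@H]12 | intermediate
4 | meta-chloroperoxybenzoic acid | OOC(=O)c1cccc(Cl)c1 | starting material (reagent)
5 | 7β,8β-epoxy-1,10-bis-O-TBS genipin | COC(=O)C1=CO[C@@H](O[Si](C)(C)C(C)(C)C)[C@@H]2[C@@]3(CO[Si](C)(C)C(C)(C)C)O[C@H]3C[C@H]12 | intermediate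
6 | 11-hydroxy-1,10-bis-O-TBS-7β,8β-epoxide (C11 = CH2OH) | OCC1=CO[C@@H](O[Si](C)(C)C(C)(C)C)[C@@H]2[C@@]3(CO[Si](C)(C)C(C)(C)C)O[C@H]3C[C@H]12 | intermediate
7 | 1-hydroxy (lactol), 10-O-TBS, 11-OH, 7β,8β-epoxide | OCC1=CO[C@@H](O)[C@@H]2[C@@]3(CO[Si](C)(C)C(C)(C)C)O[C@H]3C[C@H]12 | intermediate
8 | isovaleryl chloride | CC(C)CC(=O)Cl | starting material (reagent)
9 | 1,11-di-O-isovaleryl-10-O-TBS-7β,8β-epoxide | CC(C)CC(=O)OCC1=CO[C@@H](OC(=O)CC(C)C)[C@@H]2[C@@]3(CO[Si](C)(C)C(C)(C)C)O[C@H]3C[C@H]12 | intermediate
10 | 10-hydroxy-1,11-di-O-isovaleryl-7β,8β-epoxide | CC(C)CC(=O)OCC1=CO[C@@H](OC(=O)CC(C)C)[C@@H]2[C@@]3(CO)O[C@H]3C[C@H]12 | intermediate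
11 | acetic anhydride | CC(=O)OC(C)=O | starting material (reagent)
12 | 10-O-acetyl-1,11-di-O-isovaleryl-7β,8β-epoxide | CC(C)CC(=O)OCC1=CO[C@@H](OC(=O)CC(C)C)[C@@H]2[C@@]3(COC(C)=O)O[C@H]3C[C@H]12 | intermediate
13 | water | O | starting material (reagent)
14 | target, CID42638123 (10-OAc, 1,11-di-O-isovaleryl, 7β,8α-diol) | CC(=O)OC[C@]1(O)[C@H]2[C@H](OC(=O)CC(C)C)OC=C(COC(=O)CC(C)C)[C@H]2C[C@@H]1O | target

**Totals:** 8 steps in total, and the longest linear sequence is also 8 steps, all starting from genipin.

**Three steps most likely to fail**

1. **Step 8 (acetoxonium opening).**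
   - Risks: the acylal and enol ether are acid-sensitive and can decompose to baldrinal-type products. Regiochemistry of the orthoester collapse and acyl migration to C7-OH are also uncertain.
   - Fallback: move the trans-diol formation before any acylation. On the 10-OH epoxy alcohol with C1-OTBS and C11-OH, do a base-mediated Payne rearrangement and hydroxide opening at C10 to give the 7β,8α,10-triol with C8 configuration inverted. Then acylate C11, C10 and C1 selectively in that order.
2. **Steps 4–5 (anomeric desilylation, lactol stability, C1 stereocontrol).**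
   - Risks: selectivity of anomeric over primary TBS cleavage, decomposition of the lactol, and a poor 1S:1R ratio on acylation.
   - Fallback: protect C1 as the methyl acetal (genipin, MeOH, H+) and leave C10-OH free during the DIBAL step. Convert OMe to OiVal at the end by acylative acetal exchange (isovaleric anhydride, Lewis acid), with the C1 epimers separated at that stage.
3. **Step 2 (epoxidation facial selectivity and chemoselectivity, and epoxide survival in step 3).**
   - Risks: mCPBA may attack the enol ether or give a mixture of faces, and DIBAL may open the epoxide.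
   - Fallback: reduce the ester first (as in step 3, before epoxidation). Then use a vanadium-catalysed, C10-OH-directed epoxidation (VO(acac)2, TBHP), which is selective for the allylic alcohol over the enol ether, and carry on with steps 4–8.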